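The constants of the steps are not on hand, but the plateaus of the earlier runs give one ratio of them, enough to argue over these flasks.

| flask | substrate | reagent | temperature | remark | time |
|---|---|---|---|---|---|
| cedar | 0.050 M | 0.125 M | −35 °C | run made earlier |  |
| ash | 0.070 M | 0.125 M | −20 °C | run made earlier |  |
| maple | 0.11 M | 0.125 M | −35 °C | run made earlier |  |
| alder | 0.050 M | 0.25 M | −20 °C | run made earlier |  |
| dusk | 0.050 M (fed, over 10 d) | 0.125 M | −20 °C | all else is in the flask from the start; the feed brings no volume worth counting | 15 d |
| midnight | 0.050 M | 0.125 M (fed, over 10 d) |  | the addition at −60 °C, then warmed to −20 °C; the feed brings no volume worth counting | 15 d |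
| summer | 0.050 M | 0.125 M (fed, over 10 d) | −20 °C | all else is in the flask from the start; the feed brings no volume worth counting | 15 d |
| autumn | 0.050 M | 0.125 M (in portions, 4, over 10 d) | −20 °C | first portion at the start, last at 10 d | 15 d |

| run | time / d | over-reaction product / % | target / % |
|---|---|---|---|
| cedar | 8.00 | 42.4 | 41.8 |
| cedar | 15.0 | 57.1 | 25.0 |
| cedar | 25.0 | 68.1 | 12.2 |
| cedar | 30.0 | 72.3 | 10.0 |
| ash | 2.50 | 47.3 | 26.4 |
| ash | 6.00 | 60.2 | 9.3 |
| ash | 12.0 | 65.8 | 2.4 |
| ash | 20.0 | 67.1 | 0.4 |
| maple | 10.0 | 17.4 | 54.1 |
| maple | 20.0 | 21.5 | 46.7 |
| maple | 30.0 | 24.9 | 42.6 |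
| maple | 40.0 | 25.1 | 40.0 |
| alder | 1.25 | 75.9 | 11.2 |
| alder | 3.00 | 85.5 | 1.4 |
| alder | 8.00 | 86.8 | 0 |
| alder | 20.0 | 86.7 | 0.2 |

(each reading ± 0.5 percentage points)
1. the flask that comes out highest in amount of over-reaction product, in percent of the substrate charged, or "all alike" when all lie within 1.5 percentage points (dusk / midnight / summer / autumn / all alike)
2. over-reaction product at the end, in percent of the substrate charged, dusk
3. over-reaction product at the end, in percent of the substrate charged, midnight
4. over-reaction product at the end, in percent of the substrate charged, summer
5. over-reaction product at the end, in percent of the substrate charged, autumn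
- in percentages every species weighs as the substrate in it: one side product counts as two
- steps thought possible: substrate + reagent -> target; substrate + target -> side product; reagent + target -> over-reaction product; target <-> isomer of the product

At −20 °C the over-reaction product of ash reads 67.1% and that of alder 86.7% at 20.0 d, with target down to 0.4% and 0.2%, so I take these readings as plateaus. Take the shortfall from complete over-reaction, divide it by the over-reaction product, then divide by the charged ratio of substrate to reagent. Ash gives 0.876 and alder 0.767, somewhat more in ash, so the figure is rough. Their mean, 0.821, is the fork constant, a lumped selectivity factor for what becomes of target; side product and isomer both sit in its shortfall.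

One chemist argues from the charge. Dusk, midnight, summer and autumn are each charged with substrate and reagent at 0.400, so each should end at one over the quantity one plus fork constant times ratio, which is 75.3%, and they come out alike.

The other answers that the ratio counts as it stands in the flask at each moment. Taken at half the charged ratio, dusk reaches 85.9%, so dusk lies above the mixed value. Autumn's first portion, 31.2 mM of reagent against 0.050 M of substrate, gives 43.2% by the same formula, and summer starts with its reagent still to come.

The second reckoning is the one to hold: dusk on top, summer and autumn far down. Midnight gets no figure from this, since its reagent goes in at −60 °C and the fork constant was read at −20 °C.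

The forecast names dusk and gives dusk 81%, midnight 69%, summer 30% and autumn 24%, on the ground that “Dusk keeps substrate scarce and reagent plentiful”.

    substrate + reagent → target, rate k1*[substrate]^1.5*[reagent]^0.5 (k = 0.00270 L mol⁻¹ s⁻¹, Ea = 56.0 kJ mol⁻¹)
    substrate + target → side product (k = 3.50 × 10⁻⁴ L mol⁻¹ s⁻¹, Ea = 59.0 kJ mol⁻¹)
    reagent + target → over-reaction product (k = 1.10 × 10⁻⁴ L mol⁻¹ s⁻¹, Ea = 66.0 kJ mol⁻¹)
    target ⇌ isomer of the product (K = 13.0, k = 7.70 × 10⁻⁷ s⁻¹, Ea = 94.0 kJ mol⁻¹, ΔH = −25.0 kJ mol⁻¹)
    (constants at −20 °C)

Dusk ends highest at 79.7%, with midnight at 71.0%, summer at 26.8% and autumn at 23.1%. Summer holds 63.3% of side product at the end, dusk 10.4%. Read backward through the fork constant, dusk worked at a ratio of 0.310 and summer at 3.32, ten times as much from the same charge. Dosing quickly brings both toward the mixed 75.3%: over 1.00 d, dusk ends at 75.2% and summer at 62.4%.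

The runs were generated by integration for an exercise; the scatter is artificial.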